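**Retrosynthetic overview**

1. Ring locants: C1 (CH3 and vinyl), C2 (CH2), C3 (acyloxy), C4 (1-carboxyvinyl), C5 (OH), C6 (3-hydroxyprop-1-en-2-yl); the β face is that of the C1 methyl. The plan rests on this pattern of the cyclohexane ring: C1 and C6 are the β- and α-carbons of a C5 carbonyl and the C3 oxygen is trans to the C1 methyl, so a 5-silyloxy-3-vinylcyclohex-2-enone can accept CH3 at C1 anti to that oxygen and an alkenyl group at C6.
2. Late disconnections: C4 acrylic acid from a PMB-protected allylic alcohol (DDQ, MnO2, NaClO2); C3 ester from (Z)-4-acetoxy-2-methylbut-2-enoic acid (from 3-methylfuran-2(5H)-one); axial C5–OH from the C5 ketone; C4–alkenyl bond by Pd-catalysed zinc-enolate alkenylation.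
3. Key disconnection: the C1–CH3 and C6–alkenyl bonds, made in one flask from enone 8, MeMgBr and bromide 10 (Cu-catalysed 1,4-addition, then Pd-catalysed alkenylation of the zinc enolate).
4. Enone 8 from phloroglucinol: NaBH4 reduction, ethyl enol ether, lipase resolution, silylation, vinyl Grignard addition with carbonyl transposition.
5. Ring order: the only ring, the cyclohexane, is carried intact from phloroglucinol; no ring is formed at any stage.

Key step: step 7

Assumption: the lipase acetylates the (S)-enantiomer of 3 faster (size model for secondary alcohols, with the ethoxy-bearing ring arm as the large group), so that (R)-4 is the alcohol left unreacted.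

**Route**

Step 1
Reactants: 1 phloroglucinol
Product: 2 5-hydroxycyclohexane-1,3-dione
Conditions: NaBH4, H2O, 0 °C to rt; then HCl to pH 4, 0 °C
Reagents that add atoms: none
Why: Phloroglucinol reacts as its triketo tautomer, hydride reduces one carbonyl and the remaining 1,3-dione, held as its enolate, resists further reduction (borohydride reduction of a polyhydroxybenzene); cold, mild acidification avoids dehydration to resorcinol.

Step 2
Reactants: 2 5-hydroxycyclohexane-1,3-dione
Product: 3 rac-3-ethoxy-5-hydroxycyclohex-2-en-1-one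
Conditions: EtOH, TsOH·H2O (cat.), 3 Å molecular sieves, rt
Reagents that add atoms: ethanol CCO
Why: Acid-catalysed O-alkylation of a cyclic 1,3-dione (vinylogous esterification) proceeds at room temperature without touching the secondary alcohol; either carbonyl reacts, so the product is racemic.

Step 3
Reactants: 3 rac-3-ethoxy-5-hydroxycyclohex-2-en-1-one
Product: 4 (R)-3-ethoxy-5-hydroxycyclohex-2-en-1-one
Conditions: Candida antarctica lipase B (immobilised), vinyl acetate, t-BuOMe, 30 °C, to just past half conversion; chromatography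
Reagents that add atoms: none
Why: Lipase-catalysed kinetic resolution by irreversible transesterification should acetylate the (S)-alcohol and, when run past half conversion, leave the slow-reacting (R)-alcohol in high enantiomeric purity; this sets the C3 oxygen stereocentre.

Step 4
Reactants: 4 (R)-3-ethoxy-5-hydroxycyclohex-2-en-1-one
Product: 5 (R)-5-(tert-butyldimethylsilyloxy)-3-ethoxycyclohex-2-en-1-one
Conditions: TBSCl, imidazole, DMF, rt
Reagents that add atoms: tert-butyldimethylsilyl chloride CC(C)(C)[Si](C)(C)Cl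
Why: Standard silylation of a secondary alcohol under neutral conditions that leave the vinylogous ester untouched.

Step 5
Reactants: 5 (R)-5-(tert-butyldimethylsilyloxy)-3-ethoxycyclohex-2-en-1-one; 6 vinylmagnesium bromide
Product: 8 (S)-5-(tert-butyldimethylsilyloxy)-3-vinylcyclohex-2-en-1-one, via magnesium alkoxide 7 (not isolated)
Conditions: CH2=CHMgBr, THF, −78 to 0 °C; then 1 M HCl, 0 °C
Reagents that add atoms: water O
Why: Stork–Danheiser sequence: 1,2-addition to the vinylogous ester carbonyl, then acid-promoted ionisation of the doubly allylic carbinol and hydrolysis of the enol ether transposes the carbonyl; the stereocentre is not involved and only its descriptor changes.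

Step 6
Reactants: 9 2-bromoprop-2-en-1-ol
Product: 10 tert-butyl[(2-bromoprop-2-en-1-yl)oxy]diphenylsilane
Conditions: TBDPSCl, imidazole, CH2Cl2, rt
Reagents that add atoms: tert-butyldiphenylsilyl chloride CC(C)(C)[Si](Cl)(c1ccccc1)c1ccccc1
Why: Standard silylation of a primary allylic alcohol; the alkenyl bromide is inert.

Step 7
Reactants: 8 (S)-5-(tert-butyldimethylsilyloxy)-3-vinylcyclohex-2-en-1-one; 11 methylmagnesium bromide; 10 tert-butyl[(2-bromoprop-2-en-1-yl)oxy]diphenylsilane
Product: 14 (2R,3S,5S)-5-(tert-butyldimethylsilyloxy)-2-[3-(tert-butyldiphenylsilyloxy)prop-1-en-2-yl]-3-methyl-3-vinylcyclohexan-1-one, via magnesium enolate 12 (not isolated), via zinc enolate 13 (not isolated)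
Conditions: MeMgBr, Cu(OTf)2 (3 mol%), chiral 1,3-diaryl-4,5-diphenylimidazolinium salt (4 mol%, enantiomer matched to the substrate), Et2O, −30 to 0 °C; ZnCl2, THF, 0 °C; then 10, Pd(dba)2 (5 mol%), P(t-Bu)3 (10 mol%), THF, rt to 40 °C; aq. NH4Cl; Et3N, CH2Cl2, rt (C6 equilibration)
Reagents that add atoms: none
Why: Proposed new method: MeMgBr forms a carbene-ligated methylcopper species (monovalent copper) that complexes the enone, adds at C1 to give a trivalent copper σ-allyl intermediate and reductively eliminates the C1–CH3 bond, leaving the C5–C6 magnesium enolate 12; ZnCl2 turns this into zinc enolate 13, which enters a zerovalent palladium cycle (oxidative addition of bromide 10, enolate transmetalation, reductive elimination) to make the C6–alkenyl bond. The closest known reaction types are the Cu(OTf)2/carbene-catalysed 1,4-addition of Grignard reagents to 3-alkenylcyclohexenones that creates quaternary centres and the palladium-catalysed α-alkenylation of ketone enolates (Negishi-type coupling of zinc enolates); running both in one flask on one enolate is the untested part. No ring is closed: two bonds are added to a ring that already exists. C1 is set by axial delivery of methyl to the half-chair of the enone on the face anti to the C3 silyloxy group, and the ligand enantiomer is chosen to reinforce this substrate bias; C6 is α to the ketone and allylic, so it should equilibrate to the epimer with the alkenyl arm equatorial and cis to the C1 methyl, since the other epimer needs either an axial arm or a syn-diaxial C1-vinyl/C3-silyloxy pair. The step needs 1,4- and not 1,6-regioselectivity on the dienone, for which the strongly donating carbene (fast reductive elimination before copper migrates to the vinyl terminus) is relied on, and it needs the enolate to stay at C5–C6, which the zinc enolate should do because it equilibrates slowly and cannot expel the C3 silyloxy group from that position.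

Step 8
Reactants: 9 2-bromoprop-2-en-1-ol
Product: 15 1-{[(2-bromoprop-2-en-1-yl)oxy]methyl}-4-methoxybenzene
Conditions: NaH, 4-MeOC6H4CH2Cl, Bu4NI (cat.), THF/DMF, 0 °C to rt
Reagents that add atoms: 4-methoxybenzyl chloride COc1ccc(CCl)cc1
Why: Williamson etherification of the primary allylic alkoxide; the alkenyl bromide does not react under these conditions.

Step 9
Reactants: 14 key-step ketone; 15 1-{[(2-bromoprop-2-en-1-yl)oxy]methyl}-4-methoxybenzene
Product: 18 (2R,3S,5S,6R)-5-(tert-butyldimethylsilyloxy)-2-[3-(tert-butyldiphenylsilyloxy)prop-1-en-2-yl]-6-[3-(4-methoxybenzyloxy)prop-1-en-2-yl]-3-methyl-3-vinylcyclohexan-1-one, via lithium enolate 16 (not isolated), via zinc enolate 17 (not isolated)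
Conditions: LiN(i-Pr)2, THF, −78 °C; ZnCl2, −78 to 0 °C; then 15, Pd(dba)2 (5 mol%), P(t-Bu)3 (10 mol%), THF, rt; DBU (cat.), CH2Cl2, rt if C4 equilibration is needed
Reagents that add atoms: none
Why: Kinetic deprotonation should take the unhindered axial C4–H and not the neopentylic tertiary C6–H, and zinc enolate 17 couples with 15 at zerovalent palladium (Pd-catalysed ketone α-alkenylation, Negishi type); the equatorial C3 silyloxy group lies in the enolate plane, so β-elimination is stereoelectronically disfavoured, and the epimerisable C4 centre should settle equatorial, trans to the C3 oxygen.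

Step 10
Reactants: 18 C4,C6-dialkenyl ketone
Product: 19 axial C5 alcohol (C5–OH β, cis to the C4 and C6 arms and to the C1 methyl)
Conditions: LiBH(s-Bu)3, THF, −78 to −40 °C; then NaOH, H2O2, 0 °C
Reagents that add atoms: none
Why: The axial C1 methyl blocks the axial trajectory at C5 and the bulky hydride attacks from the equatorial side (substrate- and reagent-controlled ketone reduction), which sets C5 as the axial alcohol.

Step 11
Reactants: 19 axial C5 alcohol
Product: 20 C3,C5-diol (C3–OH α equatorial, C5–OH β axial)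
Conditions: CSA (cat.), MeOH/CH2Cl2, 0 °C to rt
Reagents that add atoms: none
Why: Acid-catalysed methanolysis cleaves the secondary tert-butyldimethylsilyl ether much faster than the primary tert-butyldiphenylsilyl ether and leaves the PMB ether untouched (selective desilylation).

Step 12
Reactants: 21 3-methylfuran-2(5H)-one
Product: 23 (Z)-4-acetoxy-2-methylbut-2-enoic acid, via potassium (Z)-4-hydroxy-2-methylbut-2-enoate 22 (not isolated)
Conditions: KOH (1 equiv), MeOH/H2O, 0 °C to rt, evaporate; Ac2O, pyridine, DMAP (cat.), 0 °C; aq. NaHCO3, then HCl to pH 3, 0 °C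
Reagents that add atoms: potassium hydroxide [K+].[OH-]; acetic anhydride CC(=O)OC(C)=O
Why: Saponification opens the lactone to the hydroxy carboxylate with the Z geometry fixed by the ring, and acetylation of the primary alcohol with hydrolysis of any mixed anhydride on work-up should give the acid; material that recloses is recovered as 21.

Step 13
Reactants: 20 C3,C5-diol; 23 (Z)-4-acetoxy-2-methylbut-2-enoic acid
Product: 25 C3 (Z)-4-acetoxy-2-methylbut-2-enoate with free C5–OH, via mixed anhydride 24 (not isolated)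
Conditions: 2,4,6-Cl3C6H2COCl, Et3N, THF, 0 °C to rt; then 20, DMAP, toluene, rt
Reagents that add atoms: none
Why: Yamaguchi esterification through mixed anhydride 24 should acylate the equatorial C3–OH in preference to the axial C5–OH, which is flanked by two branched carbons and syn-axial to the C1 methyl; fast acyl transfer at room temperature is chosen to keep the Z geometry.

Step 14
Reactants: 25 C3 ester with free C5–OH
Product: 26 C5 triethylsilyl ether
Conditions: Et3SiOTf, 2,6-lutidine, CH2Cl2, −78 to 0 °C
Reagents that add atoms: triethylsilyl triflate CC[Si](CC)(CC)OS(=O)(=O)C(F)(F)F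
Why: Silyl triflate silylation reaches even the hindered axial alcohol; the C5 oxygen is capped because a free γ-hydroxyl would trap the aldehyde of step 16 as a lactol that is oxidised on to the lactone.

Step 15
Reactants: 26 C5 triethylsilyl ether
Product: 27 primary allylic alcohol on the C4 arm
Conditions: DDQ, CH2Cl2/pH 7 phosphate buffer, 0 °C
Reagents that add atoms: none
Why: Oxidative cleavage of the PMB ether by DDQ (hydride abstraction, hydrolysis of the oxocarbenium ion) under buffered conditions leaves silyl ethers, esters and alkenes intact.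

Step 16
Reactants: 27 primary allylic alcohol
Product: 28 2-substituted acrolein on the C4 arm
Conditions: MnO2, CH2Cl2, rt
Reagents that add atoms: none
Why: MnO2 oxidises the allylic alcohol selectively to the enal and no other free hydroxyl is present.

Step 17
Reactants: 28 enal
Product: 29 acrylic acid with C5–OSiEt3 and tert-butyldiphenylsilyl ether in place
Conditions: NaClO2, NaH2PO4, 2-methylbut-2-ene, t-BuOH/H2O, 0 °C to rt
Reagents that add atoms: sodium chlorite [Na+].[O-]Cl=O
Why: Pinnick oxidation converts the enal to the α-substituted acrylic acid without touching the alkenes, because the hypochlorous acid formed is scavenged by 2-methylbut-2-ene.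

Step 18
Reactants: 29 bis-silylated acid
Product: 30 target acid CNP0261293.3
Conditions: Bu4NF, AcOH (1:1), THF, 0 °C to rt; work-up at pH 5, 0 °C
Reagents that add atoms: none
Why: Buffered fluoride cleaves the triethylsilyl and tert-butyldiphenylsilyl ethers (global desilylation) while the acetate and the enoate survive, and the acid, held as its carboxylate, should not lactonise onto the cis C5–OH.

**Compound list**

1 | phloroglucinol | Oc1cc(O)cc(O)c1 | starting material
2 | 5-hydroxycyclohexane-1,3-dione | O=C1CC(O)CC(=O)C1 | intermediate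
3 | rac-3-ethoxy-5-hydroxycyclohex-2-en-1-one | CCOC1=CC(=O)CC(O)C1 | intermediate
4 | (R)-3-ethoxy-5-hydroxycyclohex-2-en-1-one | CCOC1=CC(=O)C[C@H](O)C1 | intermediate
5 | (R)-5-(tert-butyldimethylsilyloxy)-3-ethoxycyclohex-2-en-1-one | CCOC1=CC(=O)C[C@H](O[Si](C)(C)C(C)(C)C)C1 | intermediate
6 | vinylmagnesium bromide | C=C[Mg]Br | starting material
7 | bromomagnesium 5-(tert-butyldimethylsilyloxy)-3-ethoxy-1-vinylcyclohex-2-en-1-olate (silyloxy centre as in 5, carbinol centre both epimers) | CCOC1=CC(O[Mg]Br)(C=C)C[C@H](O[Si](C)(C)C(C)(C)C)C1 | intermediate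
8 | (S)-5-(tert-butyldimethylsilyloxy)-3-vinylcyclohex-2-en-1-one | C=CC1=CC(=O)C[C@@H](O[Si](C)(C)C(C)(C)C)C1 | intermediate
9 | 2-bromoprop-2-en-1-ol | OCC(Br)=C | starting material
10 | tert-butyl[(2-bromoprop-2-en-1-yl)oxy]diphenylsilane | C=C(Br)CO[Si](c1ccccc1)(c1ccccc1)C(C)(C)C | intermediate
11 | methylmagnesium bromide | C[Mg]Br | starting material
12 | bromomagnesium C5–C6 enolate of the C1-methyl adduct of 8 | C=C[C@]1(C)C[C@H](O[Si](C)(C)C(C)(C)C)CC(O[Mg]Br)=C1 | intermediate
13 | chlorozinc C5–C6 enolate of the C1-methyl adduct of 8 | C=C[C@]1(C)C[C@H](O[Si](C)(C)C(C)(C)C)CC(O[Zn]Cl)=C1 | intermediate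
14 | (2R,3S,5S)-5-(tert-butyldimethylsilyloxy)-2-[3-(tert-butyldiphenylsilyloxy)prop-1-en-2-yl]-3-methyl-3-vinylcyclohexan-1-one (C5 ketone; C1 methyl cis to the C6 arm and trans to the C3 oxygen) | C=C[C@]1(C)C[C@H](O[Si](C)(C)C(C)(C)C)CC(=O)[C@H]1C(=C)CO[Si](c2ccccc2)(c2ccccc2)C(C)(C)C | intermediate
15 | 1-{[(2-bromoprop-2-en-1-yl)oxy]methyl}-4-methoxybenzene | C=C(Br)COCc1ccc(OC)cc1 | intermediate
16 | lithium C4–C5 enolate of 14 | C=C[C@]1(C)C[C@H](O[Si](C)(C)C(C)(C)C)C=C(O[Li])[C@H]1C(=C)CO[Si](c2ccccc2)(c2ccccc2)C(C)(C)C | intermediate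
17 | chlorozinc C4–C5 enolate of 14 | C=C[C@]1(C)C[C@H](O[Si](C)(C)C(C)(C)C)C=C(O[Zn]Cl)[C@H]1C(=C)CO[Si](c2ccccc2)(c2ccccc2)C(C)(C)C | intermediate
18 | (2R,3S,5S,6R)-5-(tert-butyldimethylsilyloxy)-2-[3-(tert-butyldiphenylsilyloxy)prop-1-en-2-yl]-6-[3-(4-methoxybenzyloxy)prop-1-en-2-yl]-3-methyl-3-vinylcyclohexan-1-one (C4 arm β, trans to the C3 oxygen) | C=C[C@]1(C)C[C@H](O[Si](C)(C)C(C)(C)C)[C@@H](C(=C)COCc2ccc(OC)cc2)C(=O)[C@H]1C(=C)CO[Si](c3ccccc3)(c3ccccc3)C(C)(C)C | intermediate
19 | C5 axial alcohol from 18 (C5–OH β; ring configuration as in 30; C3–OTBS, C4 arm OPMB, C6 arm OTBDPS) | C=C[C@]1(C)C[C@H](O[Si](C)(C)C(C)(C)C)[C@@H](C(=C)COCc2ccc(OC)cc2)[C@@H](O)[C@H]1C(=C)CO[Si](c3ccccc3)(c3ccccc3)C(C)(C)C | intermediate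
20 | C3,C5-diol (C3–OH α, C5–OH β; C4 arm OPMB, C6 arm OTBDPS) | C=C[C@]1(C)C[C@H](O)[C@@H](C(=C)COCc2ccc(OC)cc2)[C@@H](O)[C@H]1C(=C)CO[Si](c3ccccc3)(c3ccccc3)C(C)(C)C | intermediate
21 | 3-methylfuran-2(5H)-one | CC1=CCOC1=O | starting material
22 | potassium (Z)-4-hydroxy-2-methylbut-2-enoate | C/C(=C/CO)C(=O)[O-].[K+] | intermediate
23 | (Z)-4-acetoxy-2-methylbut-2-enoic acid | CC(=O)OC/C=C(/C)C(=O)O | intermediate
24 | (Z)-4-acetoxy-2-methylbut-2-enoic 2,4,6-trichlorobenzoic anhydride | CC(=O)OC/C=C(/C)C(=O)OC(=O)c1c(Cl)cc(Cl)cc1Cl | intermediate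
25 | C3 (Z)-4-acetoxy-2-methylbut-2-enoate of 20 with free C5–OH | C=C[C@]1(C)C[C@H](OC(=O)/C(C)=C\COC(C)=O)[C@@H](C(=C)COCc2ccc(OC)cc2)[C@@H](O)[C@H]1C(=C)CO[Si](c3ccccc3)(c3ccccc3)C(C)(C)C | intermediate
26 | C5 triethylsilyl ether of 25 | C=C[C@]1(C)C[C@H](OC(=O)/C(C)=C\COC(C)=O)[C@@H](C(=C)COCc2ccc(OC)cc2)[C@@H](O[Si](CC)(CC)CC)[C@H]1C(=C)CO[Si](c3ccccc3)(c3ccccc3)C(C)(C)C | intermediate
27 | allylic alcohol (C4 arm CH2OH) from 26 | C=C[C@]1(C)C[C@H](OC(=O)/C(C)=C\COC(C)=O)[C@@H](C(=C)CO)[C@@H](O[Si](CC)(CC)CC)[C@H]1C(=C)CO[Si](c3ccccc3)(c3ccccc3)C(C)(C)C | intermediate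
28 | enal (C4 arm CHO) | C=C[C@]1(C)C[C@H](OC(=O)/C(C)=C\COC(C)=O)[C@@H](C(=C)C=O)[C@@H](O[Si](CC)(CC)CC)[C@H]1C(=C)CO[Si](c3ccccc3)(c3ccccc3)C(C)(C)C | intermediate
29 | acrylic acid (C4 arm CO2H) with C5–OSiEt3 and C6 arm OTBDPS | C=C[C@]1(C)C[C@H](OC(=O)/C(C)=C\COC(C)=O)[C@@H](C(=C)C(=O)O)[C@@H](O[Si](CC)(CC)CC)[C@H]1C(=C)CO[Si](c3ccccc3)(c3ccccc3)C(C)(C)C | intermediate
30 | CNP0261293.3, (1S,3S,4S,5S,6R) in the ring locants of the overview | C=C[C@]1(C)C[C@H](OC(=O)/C(C)=C\COC(C)=O)[C@@H](C(=C)C(=O)O)[C@@H](O)[C@H]1C(=C)CO | target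

**Step count**

Total: 18 steps. Longest linear sequence: 15 steps (1–5, 7, 9–11, 13–18) from phloroglucinol; steps 6, 8 and 12 are one-step side branches.

**Steps most likely to fail**

1. Step 7. Methyl may be delivered to the vinyl terminus (1,6-addition) instead of C1; methyl leaves trivalent copper slowly, which gives the copper time to migrate along the allyl system. The magnesium or zinc enolate may also fail to enter the palladium cycle before it equilibrates and loses silanol. The fallback uses known chemistry, sets out from 5 and returns at 14. Lithium (trimethylsilyl)acetylide (THF, −78 °C) followed by 1 M HCl would convert 5 into (S)-5-(tert-butyldimethylsilyloxy)-3-[(trimethylsilyl)ethynyl]cyclohex-2-en-1-one F1; 3-alkynylcyclohexenones are a substrate class in which the 1,4-addition of Grignard reagents with Cu(OTf)2 and a carbene ligand is the established outcome, and the silyl cap shields the alkyne terminus. MeMgBr with Cu(OTf)2 and the same carbene, quenched with Me3SiCl, would give the C5–C6 trimethylsilyl enol ether of the C1-methyl adduct F2, which is isolated. MeLi and then ZnCl2 would regenerate the enolate for a separate Pd(dba)2/P(t-Bu)3 coupling with 10 to give the (trimethylsilyl)ethynyl analogue of 14 F3. K2CO3 in MeOH at 0 °C would then give the ethynyl analogue of 14 F4, and semihydrogenation (H2, Pd/CaCO3 poisoned with Pb(OAc)2, quinoline) would return 14, with C6 re-equilibrated at that stage.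

2. Step 9. Deprotonation may occur at the doubly activated C6–H instead of C4, the hindered zinc enolate may couple slowly, and the C3 silyloxy group may be lost by β-elimination if the enolate lives long at room temperature. The fallback sets out from 14 and returns at 18. 4-Methoxybenzyl propargyl ether would be lithiated (n-BuLi) and sulfenylated with PhSSPh to 1-methoxy-4-({[3-(phenylsulfanyl)prop-2-yn-1-yl]oxy}methyl)benzene F5, then oxidised with mCPBA to 1-methoxy-4-({[3-(phenylsulfonyl)prop-2-yn-1-yl]oxy}methyl)benzene F6. The kinetic lithium enolate 16 (LiN(i-Pr)2, THF, −78 °C) would add in Michael fashion to the alkyne carbon of F6 that carries the CH2OPMB group, giving the C4 vinyl sulfone adduct F7 at low temperature without palladium. Reductive desulfonylation (Na(Hg), Na2HPO4, MeOH/THF, −20 °C) would return 18.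

3. Step 13. The activated Z-acid may isomerise to the E-enoyl unit by reversible conjugate addition of DMAP, and the mixed anhydride may collapse to the butenolide with transfer of acetyl. The fallback builds the Z-alkene after the ester bond exists; it sets out from 20 and returns at 26. 2-[Bis(2,2,2-trifluoroethoxy)phosphoryl]propanoic acid F8 (from its commercial ethyl ester, LiOH, aqueous THF, 0 °C) would be coupled to the C3–OH of 20 (EDC·HCl, DMAP, CH2Cl2) to give the C3 phosphonopropanoate of 20 F9. Silylation (Et3SiOTf, 2,6-lutidine) would give its C5 triethylsilyl ether F10. Still–Gennari olefination (KN(SiMe3)2, 18-crown-6, THF, −78 °C, then 2-oxoethyl acetate) should give the Z-enoate 26 directly.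

**Further compounds**

F1 | step 7 | (S)-5-(tert-butyldimethylsilyloxy)-3-[(trimethylsilyl)ethynyl]cyclohex-2-en-1-one | C[Si](C)(C)C#CC1=CC(=O)C[C@@H](O[Si](C)(C)C(C)(C)C)C1
F2 | step 7 | C5–C6 trimethylsilyl enol ether of the C1-methyl adduct of F1 | C[Si](C)(C)C#C[C@]1(C)C[C@H](O[Si](C)(C)C(C)(C)C)CC(O[Si](C)(C)C)=C1
F3 | step 7 | (trimethylsilyl)ethynyl analogue of 14 | C[Si](C)(C)C#C[C@]1(C)C[C@H](O[Si](C)(C)C(C)(C)C)CC(=O)[C@H]1C(=C)CO[Si](c2ccccc2)(c2ccccc2)C(C)(C)C
F4 | step 7 | ethynyl analogue of 14 | C#C[C@]1(C)C[C@H](O[Si](C)(C)C(C)(C)C)CC(=O)[C@H]1C(=C)CO[Si](c2ccccc2)(c2ccccc2)C(C)(C)C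
F5 | step 9 | 1-methoxy-4-({[3-(phenylsulfanyl)prop-2-yn-1-yl]oxy}methyl)benzene | COc1ccc(COCC#CSc2ccccc2)cc1
F6 | step 9 | 1-methoxy-4-({[3-(phenylsulfonyl)prop-2-yn-1-yl]oxy}methyl)benzene | COc1ccc(COCC#CS(=O)(=O)c2ccccc2)cc1
F7 | step 9 | C4 vinyl sulfone adduct of 14 (alkene geometry not defined) | C=C[C@]1(C)C[C@H](O[Si](C)(C)C(C)(C)C)[C@@H](C(COCc2ccc(OC)cc2)=CS(=O)(=O)c2ccccc2)C(=O)[C@H]1C(=C)CO[Si](c3ccccc3)(c3ccccc3)C(C)(C)C
F8 | step 13 | 2-[bis(2,2,2-trifluoroethoxy)phosphoryl]propanoic acid | CC(C(=O)O)P(=O)(OCC(F)(F)F)OCC(F)(F)F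
F9 | step 13 | C3 2-[bis(2,2,2-trifluoroethoxy)phosphoryl]propanoate of 20 (phosphonate carbon both epimers) | C=C[C@]1(C)C[C@H](OC(=O)C(C)P(=O)(OCC(F)(F)F)OCC(F)(F)F)[C@@H](C(=C)COCc2ccc(OC)cc2)[C@@H](O)[C@H]1C(=C)CO[Si](c3ccccc3)(c3ccccc3)C(C)(C)C
F10 | step 13 | C5 triethylsilyl ether of F9 | C=C[C@]1(C)C[C@H](OC(=O)C(C)P(=O)(OCC(F)(F)F)OCC(F)(F)F)[C@@H](C(=C)COCc2ccc(OC)cc2)[C@@H](O[Si](CC)(CC)CC)[C@H]1C(=C)CO[Si](c3ccccc3)(c3ccccc3)C(C)(C)C
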